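**Plan**

- Numbering: C1 is the carboxyl carbon, C3 and C5 are the ring carbons (O2 on C3, O1 on C5), C6–C20 is the side chain. The retrosynthesis cuts C14=C15 (Julia–Kocienski), C12=C13 (Wittig), C7–C8 (cross-metathesis, then saturation), C5–C6 (allylation), and last the two ring C–O bonds C3–O2 and C5–O1.
- Enabling feature: C1–C5, both methyl branches and the oxygen on C5 are the ring atoms of 4,6-dimethyl-2-pyrone. Its ring opening gives a keto-enoate whose ketone carbon (C5) and enoate β-carbon (C3) are 1,3-related, so H2O2 can bridge them to the 1,2-dioxolane ring O1–O2–C3–C4–C5.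
- Forward order: the dioxolane ring closes first and is locked as a bridged peroxylactone (second ring). Allylation at C5 reopens the lactone ring, and the chain is then grown outwards from C6 to C20.
- Stereochemistry: C3 comes from a chiral amine–squaramide catalyst in the peroxy-Michael closure. C5 comes from attack of the allylsilane anti to the departing carboxylate. 12E comes from a stabilised ylide, 14E from the Julia–Kocienski reaction, and 17Z from (Z)-hex-3-en-1-ol.

Key step: step 2

Assumption: the sense of induction of the peroxy-Michael closure cannot be derived from precedent. The squaramide is used as the pseudo-enantiomer, quinine- or quinidine-derived, that delivers the drawn configuration at C3 in a test run.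

**Route**

Step 1
Reactants: 1 4,6-dimethyl-2H-pyran-2-one
Product: 3 methyl (2Z)-3-methyl-5-oxohex-2-enoate, via sodium dienolate 2 (not isolated)
Conditions: NaOMe (1.05 equiv), MeOH, 0 °C → rt; then inverse quench into AcOH/Et2O, −40 °C
Reagents that add atoms: sodium methoxide, C[O-].[Na+]
Why: Methoxide attacks the lactone carbonyl (alkoxide ring opening of a 2-pyrone by acyl substitution) and expels the stabilised dienolate 2 with the ring-derived Z geometry, and kinetic protonation of this ketone dienolate at its α-carbon (C4) should give the conjugated Z enoate 3, which is kept cold and used at once because acid or heat would close it back to 1.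

Step 2
Reactants: 3 methyl (2Z)-3-methyl-5-oxohex-2-enoate; 4 hydrogen peroxide (as its urea complex)
Product: 7 (1S,5R)-1,5-dimethyl-2,6,7-trioxabicyclo[3.2.1]octan-3-one, via ketone perhydrate 5 (not isolated), via hydroxydioxolane ester 6 (not isolated)
Conditions: urea–H2O2 (3 equiv), squaramide from 9-amino-9-deoxy-epi-quinine or 9-amino-9-deoxy-epi-quinidine and 3,5-bis(trifluoromethyl)aniline (10 mol %, whichever series gives (3R)-6), CH2Cl2/PhMe (1:1), 0 °C; filter; then (+)-camphor-10-sulfonic acid (20 mol %), 5 Å molecular sieves, CH2Cl2, rt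
Reagents that add atoms: none
Why: Proposed new method: hydrogen peroxide adds reversibly to the C5 ketone to give perhydrate 5 (C5–O1 bond), the quinuclidine nitrogen of the catalyst deprotonates the OOH group while the squaramide N–H bonds hold the ester carbonyl, and the terminal peroxide oxygen adds to the enoate β-carbon C3 (C3–O2 bond) to give 6; camphorsulfonic acid then lets the C5 hemiketal epimerise by ring–chain exchange, and only the epimer with OH cis to the CH2CO2Me arm can lactonise, so both epimers drain into 7. The closest known reaction types are ketone perhydrate or hydroperoxy ketal formation followed by amine-promoted intramolecular addition of the hydroperoxide to an enoate (racemic), and amine/hydrogen-bond-donor catalysed oxa-Michael additions that pass through hemiacetal intermediates. The 1,2-dioxolane closes 5-exo-trig and the lactone 6-exo-trig (acyl substitution with loss of methanol). The C3 stereocentre is set by the catalyst, which must select one face of the (Z)-enoate; the bridgehead acetal carbon (C5 of the target) needs no control, because the bicycle allows only the cis arrangement and this centre is re-ionised in step 3. The step needs enantioface selectivity and 1,3-regiochemistry; the latter is secured by the substrate, in which ketone and β-carbon are 1,3-related so that only the five-membered peroxide ring can form, and a squaramide is chosen as hydrogen-bond donor because hydrogen peroxide would desulfurise a thiourea.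

Step 3
Reactants: 7 (1S,5R)-1,5-dimethyl-2,6,7-trioxabicyclo[3.2.1]octan-3-one; 8 allyltrimethylsilane
Product: 9 2-[(3R,5S)-3,5-dimethyl-5-(prop-2-en-1-yl)-1,2-dioxolan-3-yl]acetic acid
Conditions: 8 (3 equiv), TiCl4 (1.1 equiv), CH2Cl2, −78 °C; then H2O
Reagents that add atoms: none
Why: Hosomi–Sakurai-type allylation of a peroxycarbenium ion, known for 3-alkoxy- and 3-acyloxy-1,2-dioxolanes: TiCl4 ionises the acyl–oxygen acetal bond at C5, the titanium carboxylate stays on the face it left, and the allylsilane should attack the planar cation from the opposite face, which places the allyl group trans to the acetic acid arm (5S) and frees the acid directly.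

Step 4
Reactants: 9 2-[(3R,5S)-3,5-dimethyl-5-(prop-2-en-1-yl)-1,2-dioxolan-3-yl]acetic acid
Product: 10 methyl 2-[(3R,5S)-3,5-dimethyl-5-(prop-2-en-1-yl)-1,2-dioxolan-3-yl]acetate
Conditions: Me3SiCHN2, PhMe/MeOH (4:1), 0 °C → rt
Reagents that add atoms: (trimethylsilyl)diazomethane, C[Si](C)(C)C=[N+]=[N-]
Why: Diazoalkane esterification: methanol desilylates the reagent to diazomethane, which is protonated by the acid and O-methylates the carboxylate under neutral conditions that leave the peroxide, both quaternary centres and the alkene untouched.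

Step 5
Reactants: 10 methyl 2-[(3R,5S)-3,5-dimethyl-5-(prop-2-en-1-yl)-1,2-dioxolan-3-yl]acetate; 11 hex-5-en-1-ol
Product: 12 methyl 2-[(3R,5S)-5-[(2E)-7-hydroxyhept-2-en-1-yl]-3,5-dimethyl-1,2-dioxolan-3-yl]acetate (E/Z mixture expected, E isomer drawn)
Conditions: 11 (4 equiv), second-generation Grubbs catalyst [RuCl2(=CHPh)(PCy3)(SIMes)] (5 mol %), CH2Cl2, 40 °C
Reagents that add atoms: none
Why: Olefin cross-metathesis between two unhindered terminal alkenes, driven by loss of ethylene and by the excess of 11; the fully substituted dialkyl peroxide should not react with the ruthenium alkylidene, and the alkene geometry is irrelevant because this double bond is saturated next.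

Step 6
Reactants: 12 methyl 2-[(3R,5S)-5-[(2E)-7-hydroxyhept-2-en-1-yl]-3,5-dimethyl-1,2-dioxolan-3-yl]acetate
Product: 13 methyl 2-[(3R,5S)-5-(7-hydroxyheptyl)-3,5-dimethyl-1,2-dioxolan-3-yl]acetate
Conditions: KO2CN=NCO2K (potassium azodicarboxylate, 10 equiv), AcOH (20 equiv, slow addition), MeOH, 0 °C → rt
Reagents that add atoms: none
Why: Diimide reduction: diimide released from the azodicarboxylate by acid transfers two hydrogens to the C7=C8 bond in a concerted syn fashion and, unlike catalytic hydrogenation, does not cleave the O–O bond.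

Step 7
Reactants: 13 methyl 2-[(3R,5S)-5-(7-hydroxyheptyl)-3,5-dimethyl-1,2-dioxolan-3-yl]acetate
Product: 14 methyl 2-[(3R,5S)-3,5-dimethyl-5-(7-oxoheptyl)-1,2-dioxolan-3-yl]acetate
Conditions: Dess–Martin periodinane (1.3 equiv), CH2Cl2, 0 °C → rt
Reagents that add atoms: none
Why: Dess–Martin oxidation of the primary alcohol stops at the C12 aldehyde under neutral conditions that leave the peroxide and the ester intact.

Step 8
Reactants: 14 methyl 2-[(3R,5S)-3,5-dimethyl-5-(7-oxoheptyl)-1,2-dioxolan-3-yl]acetate; 15 (triphenylphosphoranylidene)acetaldehyde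
Product: 16 methyl 2-[(3R,5S)-3,5-dimethyl-5-[(7E)-9-oxonon-7-en-1-yl]-1,2-dioxolan-3-yl]acetate
Conditions: 15 (1.3 equiv), PhMe, 65 °C
Reagents that add atoms: none
Why: Wittig reaction with a formyl-stabilised ylide, whose reversible addition gives the 12E enal; the conjugated product is less electrophilic than aldehyde 14, which limits a second homologation.

Step 9
Reactants: 17 (3Z)-hex-3-en-1-ol
Product: 18 5-{[(3Z)-hex-3-en-1-yl]sulfanyl}-1-phenyl-1H-tetrazole
Conditions: 1-phenyl-1H-tetrazole-5-thiol, PPh3, diisopropyl azodicarboxylate, THF, 0 °C → rt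
Reagents that add atoms: 1-phenyl-1H-tetrazole-5-thiol, Sc1nnnn1-c1ccccc1
Why: Mitsunobu thioetherification of a primary alcohol with an acidic heteroaryl thiol; the reaction is neutral and does not touch the Z alkene.

Step 10
Reactants: 18 5-{[(3Z)-hex-3-en-1-yl]sulfanyl}-1-phenyl-1H-tetrazole; 4 hydrogen peroxide (30% aqueous)
Product: 19 5-{[(3Z)-hex-3-en-1-yl]sulfonyl}-1-phenyl-1H-tetrazole
Conditions: (NH4)6Mo7O24·4H2O (10 mol %), 30% H2O2 (5 equiv), EtOH, 0 °C → rt
Reagents that add atoms: none
Why: Molybdate-catalysed peroxide oxidation takes the sulfide through the sulfoxide to the sulfone by oxygen transfer from a peroxomolybdate and is selective for sulfur over the isolated Z alkene.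

Step 11
Reactants: 16 methyl 2-[(3R,5S)-3,5-dimethyl-5-[(7E)-9-oxonon-7-en-1-yl]-1,2-dioxolan-3-yl]acetate; 19 5-{[(3Z)-hex-3-en-1-yl]sulfonyl}-1-phenyl-1H-tetrazole
Product: 20 methyl 2-[(3R,5S)-3,5-dimethyl-5-[(7E,9E,12Z)-pentadeca-7,9,12-trien-1-yl]-1,2-dioxolan-3-yl]acetate
Conditions: 19 (1.3 equiv), KN(SiMe3)2 (1.2 equiv), DME, −60 °C; then 16, −60 °C → rt; aq. NH4Cl
Reagents that add atoms: none
Why: Julia–Kocienski olefination: the potassium sulfonyl carbanion adds to the enal carbonyl, and Smiles rearrangement with anti elimination of SO2 and the tetrazolone should favour the 14E alkene with a potassium counter-ion in DME; pre-forming the anion with the sulfone in excess over the base keeps free amide base away from the β-peroxy ester, and the 12E and 17Z alkenes are not touched.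

Step 12
Reactants: 20 methyl 2-[(3R,5S)-3,5-dimethyl-5-[(7E,9E,12Z)-pentadeca-7,9,12-trien-1-yl]-1,2-dioxolan-3-yl]acetate
Product: 21 2-[(3R,5S)-3,5-dimethyl-5-[(7E,9E,12Z)-pentadeca-7,9,12-trien-1-yl]-1,2-dioxolan-3-yl]acetic acid (CNP0215994.1)
Conditions: LiOH (3 equiv), THF/H2O (3:1), 0 °C → rt; then 1 M HCl to pH 3, 0 °C
Reagents that add atoms: lithium hydroxide, [Li+].[OH-]
Why: Saponification by acyl substitution at the unhindered methyl ester; C3 and C5 are quaternary, so base-induced Kornblum–DeLaMare cleavage of the peroxide is impossible, and cold hydroxide should not move the skipped alkene into conjugation.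

**Compound list**

1 | 4,6-dimethyl-2H-pyran-2-one | Cc1cc(C)oc(=O)c1 | starting material
2 | sodium (2Z,4Z)-6-methoxy-4-methyl-6-oxohexa-2,4-dien-2-olate | C/C([O-])=C/C(C)=C\C(=O)OC.[Na+] | intermediate (not isolated)
3 | methyl (2Z)-3-methyl-5-oxohex-2-enoate | CC(=O)C/C(C)=C\C(=O)OC | intermediate
4 | hydrogen peroxide (urea complex in step 2, 30% aqueous in step 10) | OO | starting material
5 | methyl (2Z)-5-hydroperoxy-5-hydroxy-3-methylhex-2-enoate (racemic at C5) | CC(O)(OO)C/C(C)=C\C(=O)OC | intermediate (not isolated)
6 | methyl 2-[(3R)-5-hydroxy-3,5-dimethyl-1,2-dioxolan-3-yl]acetate (both C5 epimers) | CC1(O)C[C@](C)(CC(=O)OC)OO1 | intermediate (not isolated)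
7 | (1S,5R)-1,5-dimethyl-2,6,7-trioxabicyclo[3.2.1]octan-3-one | C[C@]12C[C@](C)(CC(=O)O1)OO2 | intermediate
8 | allyltrimethylsilane | C=CC[Si](C)(C)C | starting material
9 | 2-[(3R,5S)-3,5-dimethyl-5-(prop-2-en-1-yl)-1,2-dioxolan-3-yl]acetic acid | C=CC[C@@]1(C)C[C@](C)(CC(=O)O)OO1 | intermediate
10 | methyl 2-[(3R,5S)-3,5-dimethyl-5-(prop-2-en-1-yl)-1,2-dioxolan-3-yl]acetate | C=CC[C@@]1(C)C[C@](C)(CC(=O)OC)OO1 | intermediate
11 | hex-5-en-1-ol | C=CCCCCO | starting material
12 | methyl 2-[(3R,5S)-5-[(2E)-7-hydroxyhept-2-en-1-yl]-3,5-dimethyl-1,2-dioxolan-3-yl]acetate (E isomer drawn) | OCCCC/C=C/C[C@@]1(C)C[C@](C)(CC(=O)OC)OO1 | intermediate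
13 | methyl 2-[(3R,5S)-5-(7-hydroxyheptyl)-3,5-dimethyl-1,2-dioxolan-3-yl]acetate | OCCCCCCC[C@@]1(C)C[C@](C)(CC(=O)OC)OO1 | intermediate
14 | methyl 2-[(3R,5S)-3,5-dimethyl-5-(7-oxoheptyl)-1,2-dioxolan-3-yl]acetate | O=CCCCCCC[C@@]1(C)C[C@](C)(CC(=O)OC)OO1 | intermediate
15 | (triphenylphosphoranylidene)acetaldehyde | O=CC=P(c1ccccc1)(c1ccccc1)c1ccccc1 | starting material
16 | methyl 2-[(3R,5S)-3,5-dimethyl-5-[(7E)-9-oxonon-7-en-1-yl]-1,2-dioxolan-3-yl]acetate | O=C/C=C/CCCCCC[C@@]1(C)C[C@](C)(CC(=O)OC)OO1 | intermediate
17 | (3Z)-hex-3-en-1-ol | CC/C=C\CCO | starting material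
18 | 5-{[(3Z)-hex-3-en-1-yl]sulfanyl}-1-phenyl-1H-tetrazole | CC/C=C\CCSc1nnnn1-c1ccccc1 | intermediate
19 | 5-{[(3Z)-hex-3-en-1-yl]sulfonyl}-1-phenyl-1H-tetrazole | CC/C=C\CCS(=O)(=O)c1nnnn1-c1ccccc1 | intermediate
20 | methyl 2-[(3R,5S)-3,5-dimethyl-5-[(7E,9E,12Z)-pentadeca-7,9,12-trien-1-yl]-1,2-dioxolan-3-yl]acetate | CC/C=C\C/C=C/C=C/CCCCCC[C@@]1(C)C[C@](C)(CC(=O)OC)OO1 | intermediate
21 | 2-[(3R,5S)-3,5-dimethyl-5-[(7E,9E,12Z)-pentadeca-7,9,12-trien-1-yl]-1,2-dioxolan-3-yl]acetic acid | CC/C=C\C/C=C/C=C/CCCCCC[C@@]1(C)C[C@](C)(CC(=O)O)OO1 | target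

**Step count**

Total: 12 steps. Longest linear sequence: 10 steps (steps 1–8, 11, 12, from 4,6-dimethyl-2H-pyran-2-one). The sulfone branch (steps 9, 10) joins at step 11.

**Steps most likely to fail**

1. Step 2 (proposed new method). The closure may proceed with little or no asymmetric induction at C3, because the β,β-disubstituted enoate is a weak acceptor and may be held only loosely by the catalyst. The double bond may also drift towards the ketone before the perhydrate forms, the amine catalyst may be oxidised, or the lactonisation may stall. Fallback with known chemistry, setting out from 3: the racemic perhydrate/peroxy-Michael sequence with urea–H2O2 and Et2NH in CF3CH2OH should give racemic methyl 2-(5-hydroxy-3,5-dimethyl-1,2-dioxolan-3-yl)acetate F1. Camphorsulfonic acid with 5 Å sieves should close it to racemic 1,5-dimethyl-2,6,7-trioxabicyclo[3.2.1]octan-3-one F2. Allylation under the conditions of step 3 would give racemic 2-[(3R*,5S*)-3,5-dimethyl-5-(prop-2-en-1-yl)-1,2-dioxolan-3-yl]acetic acid F3. This is resolved by fractional crystallisation of the 1-phenylethylammonium salt of the 3R,5S acid F4; the amine is used as the enantiomer whose salt with the wanted acid is the less soluble one. Dilute HCl frees the acid and the route is rejoined at 9.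

2. Step 3. The allylsilane may attack the wrong face of the peroxycarbenium ion if the ion pair loosens, which would give the C5 epimer, or ionisation may occur on the peroxide side and fragment the ring. Fallback, setting out from 7: camphorsulfonic acid in MeOH with HC(OMe)3 should open the lactone to methyl 2-[(3R)-5-methoxy-3,5-dimethyl-1,2-dioxolan-3-yl]acetate F5 (both C5 epimers). SnCl4 and allyltrimethylsilane in CH2Cl2 at −78 °C, the established allylation of 3-alkoxy-1,2-dioxolanes, would then replace the methoxy group. Here the ester carbonyl can cap the cis face of the cation, and the C5 epimers of the neutral ester can be separated on silica. The route is rejoined at 10, and step 4 is no longer needed.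

3. Step 11. E selectivity may erode in the addition/Smiles/elimination sequence with a conjugated aldehyde, or deprotonation α to the ester may trigger β-elimination of the peroxide. Fallback, setting out from 17 and 16: Appel iodination of 17 (I2, PPh3, imidazole, CH2Cl2) should give (3Z)-1-iodohex-3-ene F6, and PPh3 in MeCN at 80 °C should convert it to [(3Z)-hex-3-en-1-yl]triphenylphosphonium iodide F7. Its ylide (NaN(SiMe3)2, THF, −78 °C) should react with 16 in a cis-selective Wittig reaction to give methyl 2-[(3R,5S)-3,5-dimethyl-5-[(7E,9Z,12Z)-pentadeca-7,9,12-trien-1-yl]-1,2-dioxolan-3-yl]acetate F8. A trace of I2 in CH2Cl2 under ambient light should then equilibrate only the conjugated diene to the E,E form, while the isolated Z alkene stays. The route is rejoined at 20.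

**Further compounds**

F1 | step 2 | racemic methyl 2-(5-hydroxy-3,5-dimethyl-1,2-dioxolan-3-yl)acetate (all stereoisomers) | CC1(O)CC(C)(CC(=O)OC)OO1
F2 | step 2 | racemic 1,5-dimethyl-2,6,7-trioxabicyclo[3.2.1]octan-3-one | CC12CC(C)(CC(=O)O1)OO2
F3 | step 2 | racemic 2-[(3R*,5S*)-3,5-dimethyl-5-(prop-2-en-1-yl)-1,2-dioxolan-3-yl]acetic acid (both enantiomers written) | C=CC[C@@]1(C)C[C@](C)(CC(=O)O)OO1.C=CC[C@]1(C)C[C@@](C)(CC(=O)O)OO1
F4 | step 2 | 1-phenylethylammonium 2-[(3R,5S)-3,5-dimethyl-5-(prop-2-en-1-yl)-1,2-dioxolan-3-yl]acetate (the structure does not show the hand of the enantiopure amine) | C=CC[C@@]1(C)C[C@](C)(CC(=O)[O-])OO1.CC([NH3+])c1ccccc1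
F5 | step 3 | methyl 2-[(3R)-5-methoxy-3,5-dimethyl-1,2-dioxolan-3-yl]acetate (both C5 epimers) | COC1(C)C[C@](C)(CC(=O)OC)OO1
F6 | step 11 | (3Z)-1-iodohex-3-ene | CC/C=C\CCI
F7 | step 11 | [(3Z)-hex-3-en-1-yl]triphenylphosphonium iodide | CC/C=C\CC[P+](c1ccccc1)(c1ccccc1)c1ccccc1.[I-]
F8 | step 11 | methyl 2-[(3R,5S)-3,5-dimethyl-5-[(7E,9Z,12Z)-pentadeca-7,9,12-trien-1-yl]-1,2-dioxolan-3-yl]acetate | CC/C=C\C/C=C\C=C\CCCCCC[C@@]1(C)C[C@](C)(CC(=O)OC)OO1
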